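The route rests on reading both C-allyl groups as Claisen images of O-allyl ethers. The 1,1-dimethylallyl group on C8 of ring A sits ortho to O7, and the prenyl group on C5' of ring B sits ortho to O4', C5' being the only open carbon next to that oxygen. One thermal operation on a quercetin 7-O-prenyl, 4'-O-(1,1-dimethylallyl) bis-ether, with the 5- and 3'-hydroxyls capped as methoxymethyl (MOM) ethers, therefore performs two [3,3] shifts of opposite sense and forges both C–C bonds, including the congested C8–C(CH3)2 bond. The precursor comes from a Claisen–Schmidt chalcone and an Algar–Flynn–Oyamada closure of ring C; acid then frees the two capped hydroxyls.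

Key step: step 8

Remark: the target is achiral; the only stereocentres met on the way are those of the transient dihydroflavonol 12, which is racemic (one enantiomer drawn) and is dehydrogenated in the same flask.

Step 1
Reactants: 1 2,4,6-trihydroxyacetophenone; 2 prenyl bromide (1-bromo-3-methylbut-2-ene)
Product: 3 2,6-dihydroxy-4-(prenyloxy)acetophenone
Conditions: K2CO3 (1.0 equiv), 2 (1.0 equiv), acetone, reflux
Reagents that add atoms: none
Why: Williamson etherification in which the 4-OH, the most acidic hydroxyl and the only one not held in a hydrogen bond to the acetyl carbonyl, is O-alkylated first when carbonate and bromide are limited to one equivalent, while the weak base in acetone keeps C-prenylation of the ring minor.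

Step 2
Reactants: 3 2,6-dihydroxy-4-(prenyloxy)acetophenone
Product: 4 2-hydroxy-6-(methoxymethoxy)-4-(prenyloxy)acetophenone
Conditions: MOMCl (1.2 equiv), iPr2NEt, CH2Cl2, 0 °C to rt
Reagents that add atoms: chloromethyl methyl ether, COCCl
Why: MOM acetal formation under amine base stops after one of the two equivalent ortho hydroxyls is capped, because the remaining one is tied up in the chelate with the ketone carbonyl and is not alkylated under these mild conditions.

Step 3
Reactants: 5 3,4-dihydroxybenzaldehyde; 6 2-methylbut-3-yn-2-ol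
Product: 8 3-hydroxy-4-(2-methylbut-3-yn-2-yloxy)benzaldehyde, via 2-methylbut-3-yn-2-yl trifluoroacetate 7 (not isolated)
Conditions: 6, (CF3CO)2O, DBU, MeCN, −5 °C; then 5, DBU (1.1 equiv), CuCl2·2H2O (1 mol %), MeCN, −5 to 0 °C
Reagents that add atoms: none
Why: Copper-catalysed propargylic substitution of a tertiary propargyl ester by a phenoxide (through a copper acetylide/allenylidene) gives hindered aryl 1,1-dimethylpropargyl ethers at 0 °C, and the 4-OH para to the formyl group is far more acidic than the 3-OH, so the monophenoxide generated by DBU should react at O4.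

Step 4
Reactants: 8 3-hydroxy-4-(2-methylbut-3-yn-2-yloxy)benzaldehyde
Product: 9 3-(methoxymethoxy)-4-(2-methylbut-3-yn-2-yloxy)benzaldehyde
Conditions: MOMCl, iPr2NEt, CH2Cl2, 0 °C to rt
Reagents that add atoms: chloromethyl methyl ether, COCCl
Why: MOM protection of the remaining phenol under basic, non-acidic conditions, which the acid-sensitive tertiary propargyl ether and the aldehyde tolerate.

Step 5
Reactants: 9 3-(methoxymethoxy)-4-(2-methylbut-3-yn-2-yloxy)benzaldehyde
Product: 10 3-(methoxymethoxy)-4-(2-methylbut-3-en-2-yloxy)benzaldehyde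
Conditions: H2 (1 atm, stopped at 1 equiv), Pd/CaCO3 poisoned with Pb(OAc)2, quinoline, EtOAc, 20 °C; work-up and storage below 30 °C, Et3N-deactivated silica
Reagents that add atoms: none
Why: Semi-hydrogenation of the terminal alkyne over lead-poisoned palladium stops at the vinyl group and leaves the aldehyde and both ethers untouched, and the product is kept cool because aryl 1,1-dimethylallyl ethers rearrange on mild heating.

Step 6
Reactants: 4 2-hydroxy-6-(methoxymethoxy)-4-(prenyloxy)acetophenone; 10 3-(methoxymethoxy)-4-(2-methylbut-3-en-2-yloxy)benzaldehyde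
Product: 11 (E)-2'-hydroxy-6',3-bis(methoxymethoxy)-4'-(prenyloxy)-4-(1,1-dimethylallyloxy)chalcone
Conditions: KOH (aq.), EtOH, 0 °C to rt, Ar
Reagents that add atoms: none
Why: Claisen–Schmidt condensation in which the methyl ketone enolate adds to the non-enolisable aldehyde and E1cB loss of water gives the conjugated E-enone as the thermodynamic isomer, the MOM acetals and both allyl ethers being inert to hydroxide at room temperature.

Step 7
Reactants: 11 (E)-2'-hydroxy-6',3-bis(methoxymethoxy)-4'-(prenyloxy)-4-(1,1-dimethylallyloxy)chalcone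
Product: 13 5,3'-di-O-MOM-7-O-prenyl-4'-O-(1,1-dimethylallyl)quercetin, via trans-dihydroflavonol 12 (not isolated)
Conditions: H2O2 (30% aq.), NaOH (aq.), MeOH/THF, dilute, 0 °C to rt; NH4Cl quench
Reagents that add atoms: hydrogen peroxide, OO
Why: Algar–Flynn–Oyamada reaction in which the 2'-phenoxide closes ring C at the β-carbon while hydroperoxide hydroxylates the α-carbon, and alkaline peroxide then dehydrogenates the racemic trans-dihydroflavonol 12 (aryl and OH both equatorial) so that both transient stereocentres vanish; nucleophilic peroxide leaves the isolated electron-rich olefins alone, and cold dilute conditions hold back the aurone pathway that a 6'-alkoxy group favours.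

Step 8
Reactants: 13 5,3'-di-O-MOM-7-O-prenyl-4'-O-(1,1-dimethylallyl)quercetin
Product: 15 5,3'-di-O-MOM-8-(1,1-dimethylallyl)-5'-prenylquercetin, via ring B rearranged monoether 14 (not isolated)
Conditions: PhNEt2 (degassed, dilute), Ar, 120 °C, then 190 °C
Reagents that add atoms: none
Why: Each ether undergoes a concerted, suprafacial aromatic [3,3] sigmatropic shift through a chair-like transition state followed by tautomerisation of the dienone to the phenol, and the allyl inversion of the mechanism converts the 4'-O-C(CH3)2CH=CH2 group into C5'-CH2CH=C(CH3)2 (O4'–C(CH3)2 broken, C5'–CH2 formed) and the 7-O-CH2CH=C(CH3)2 group into C8-C(CH3)2CH=CH2 (O7–CH2 broken, C8–C(CH3)2 formed). The closest known reactions are the thermal ortho-Claisen rearrangements of aryl 1,1-dimethylallyl ethers to ortho-prenylphenols and of 7-prenyloxy chromones and coumarins to 8-(1,1-dimethylallyl)-7-hydroxy compounds, here run back to back in one flask. No ring is closed and no stereocentre is formed. On ring B the tertiary ether shifts at about 120 °C and can end only at C5', because C3' carries the OMOM group and C1' the chromone, so a shift towards C3' cannot lead to an aromatic product and simply reverts. On ring A the shift needs about 190 °C and must go to C8 and not C6: the MOM cap on O5 removes the 5-OH to C4=O chelate that would favour C6, so the bond fixation of the benzopyranone (more double-bond character in C7–C8) and the crowding of C6 by the neighbouring OMOM group should direct the allyl unit to C8. Staged heating in a degassed amine solvent lets ring B finish before ring A is driven, limits loss of the tertiary group as isoprene, and keeps short the time the new 7-OH spends next to its C8 side chain at high temperature.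

Step 9
Reactants: 15 5,3'-di-O-MOM-8-(1,1-dimethylallyl)-5'-prenylquercetin
Product: 16 8-(1,1-dimethylallyl)-5'-prenylquercetin (CNP0196880.0)
Conditions: HCl (3 M aq.), MeOH, 45 °C, quenched at full conversion with NaHCO3
Reagents that add atoms: none
Why: Acid-catalysed methanolysis of the two MOM acetals (the 5-O-MOM group, peri to the carbonyl, goes first) is run at mild temperature and for a short time because prolonged acid would cyclise the ortho-allyl phenols to a chroman or a dihydrobenzofuran.

Compound list
1 | 2,4,6-trihydroxyacetophenone | CC(=O)c1c(O)cc(O)cc1O | starting material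
2 | prenyl bromide (1-bromo-3-methylbut-2-ene) | CC(C)=CCBr | starting material
3 | 1-[2,6-dihydroxy-4-(3-methylbut-2-enyloxy)phenyl]ethanone | CC(=O)c1c(O)cc(OCC=C(C)C)cc1O | intermediate
4 | 1-[2-hydroxy-6-(methoxymethoxy)-4-(3-methylbut-2-enyloxy)phenyl]ethanone | CC(=O)c1c(O)cc(OCC=C(C)C)cc1OCOC | intermediate
5 | 3,4-dihydroxybenzaldehyde | O=Cc1ccc(O)c(O)c1 | starting material
6 | 2-methylbut-3-yn-2-ol | C#CC(C)(C)O | starting material
7 | 2-methylbut-3-yn-2-yl trifluoroacetate | C#CC(C)(C)OC(=O)C(F)(F)F | intermediate
8 | 3-hydroxy-4-(2-methylbut-3-yn-2-yloxy)benzaldehyde | C#CC(C)(C)Oc1ccc(C=O)cc1O | intermediate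
9 | 3-(methoxymethoxy)-4-(2-methylbut-3-yn-2-yloxy)benzaldehyde | C#CC(C)(C)Oc1ccc(C=O)cc1OCOC | intermediate
10 | 3-(methoxymethoxy)-4-(2-methylbut-3-en-2-yloxy)benzaldehyde | C=CC(C)(C)Oc1ccc(C=O)cc1OCOC | intermediate
11 | (E)-1-[2-hydroxy-6-(methoxymethoxy)-4-(3-methylbut-2-enyloxy)phenyl]-3-[3-(methoxymethoxy)-4-(2-methylbut-3-en-2-yloxy)phenyl]prop-2-en-1-one | COCOc1cc(OCC=C(C)C)cc(O)c1C(=O)/C=C/c1ccc(OC(C)(C)C=C)c(OCOC)c1 | intermediate
12 | (±)-trans-3-hydroxy-5-(methoxymethoxy)-2-[3-(methoxymethoxy)-4-(2-methylbut-3-en-2-yloxy)phenyl]-7-(3-methylbut-2-enyloxy)chroman-4-one (racemic, one enantiomer drawn) | O=C1[C@@H](O)[C@H](c2ccc(OC(C)(C)C=C)c(OCOC)c2)Oc2cc(OCC=C(C)C)cc(OCOC)c12 | intermediate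
13 | 3-hydroxy-5-(methoxymethoxy)-2-[3-(methoxymethoxy)-4-(2-methylbut-3-en-2-yloxy)phenyl]-7-(3-methylbut-2-enyloxy)-4H-chromen-4-one | COCOc1cc(OCC=C(C)C)cc2oc(-c3ccc(OC(C)(C)C=C)c(OCOC)c3)c(O)c(=O)c12 | intermediate
14 | 3-hydroxy-2-[4-hydroxy-3-(methoxymethoxy)-5-(3-methylbut-2-enyl)phenyl]-5-(methoxymethoxy)-7-(3-methylbut-2-enyloxy)-4H-chromen-4-one | COCOc1cc(OCC=C(C)C)cc2oc(-c3cc(CC=C(C)C)c(O)c(OCOC)c3)c(O)c(=O)c12 | intermediate
15 | 3,7-dihydroxy-2-[4-hydroxy-3-(methoxymethoxy)-5-(3-methylbut-2-enyl)phenyl]-5-(methoxymethoxy)-8-(2-methylbut-3-en-2-yl)-4H-chromen-4-one | COCOc1cc(O)c(C(C)(C)C=C)c2oc(-c3cc(CC=C(C)C)c(O)c(OCOC)c3)c(O)c(=O)c12 | intermediate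
16 | 2-[3,4-dihydroxy-5-(3-methylbut-2-enyl)phenyl]-3,5,7-trihydroxy-8-(2-methylbut-3-en-2-yl)-4H-chromen-4-one | C=CC(C)(C)c1c(O)cc(O)c2c(=O)c(O)c(-c3cc(O)c(O)c(CC=C(C)C)c3)oc12 | target

Total step count: 9 steps. Longest linear sequence: 7 steps (steps 3 to 9, from 5 and 6).

Steps most likely to fail

Step 8. The double rearrangement may suffer from incomplete regiocontrol on ring A (migration to C6), from loss of the tertiary allyl group of ring B as isoprene before it shifts, and from isomerisation or cyclisation of the freshly formed ortho-(1,1-dimethylallyl)phenol at 190 °C. The fallback separates the two shifts and captures the ring A phenol as it forms. It sets out from 13, which is heated in toluene at 110 °C so that only ring B rearranges and 14 is isolated. Acetylation (Ac2O, pyridine, rt) gives the 3,4'-di-O-acetate of 14 F1. Heating F1 with Ac2O and NaOAc in PhNEt2 (sealed tube, 190 °C) carries out the ring A shift with immediate O-acetylation of the 7-OH, giving 3,7,4'-tri-O-acetyl-5,3'-di-O-MOM-8-(1,1-dimethylallyl)-5'-prenylquercetin F2. Methanolysis (K2CO3, MeOH, rt) removes the three acetates and returns to the route at 15.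

Step 7. The oxidative cyclisation may divert to five-membered ring closure with aurone formation, which the 6'-alkoxy group encourages, or degrade the product by over-oxidation. The fallback builds ring C and the C3 oxygen in separate operations. It sets out from 11, which buffered oxa-Michael closure (NaOAc, EtOH, 45 °C) converts into the racemic 5-(methoxymethoxy)-7-(prenyloxy)flavanone carrying the ring B ethers F3. The lithium enolate of F3 (LiN(SiMe3)2, THF, −78 °C) is hydroxylated with 2-(phenylsulfonyl)-3-phenyloxaziridine anti to the C2 aryl group, giving the trans-dihydroflavonol 12 as an isolated compound. Dess–Martin periodinane (NaHCO3, CH2Cl2, rt) then oxidises the C3 carbinol, and because the resulting 1,2-dicarbonyl array is simply the keto tautomer of the flavonol, the route is rejoined at 13.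

Step 3. The direct propargylation may lose regiocontrol between the two catechol hydroxyls (reaction at O3 or at both oxygens), and the free catechol may sequester the copper catalyst. The fallback differentiates the hydroxyls before the copper step. It sets out from 5, which selective 4-O-benzylation (BnBr, NaHCO3, NaI, DMF, 40 °C) converts into 4-(benzyloxy)-3-hydroxybenzaldehyde F4. MOM protection (MOMCl, iPr2NEt, CH2Cl2) gives 4-(benzyloxy)-3-(methoxymethoxy)benzaldehyde F5, and hydrogenolysis (H2, Pd/C, EtOAc, stopped at debenzylation) gives 4-hydroxy-3-(methoxymethoxy)benzaldehyde F6. Copper-catalysed propargylation of this monophenol with 7 (DBU, CuCl2·2H2O, MeCN, 0 °C) returns to the route at 9, so that step 4 is no longer needed.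

Further compounds
F1 | step 8 | 3,4'-di-O-acetyl-5,3'-di-O-MOM-7-O-prenyl-5'-prenylquercetin | COCOc1cc(OCC=C(C)C)cc2oc(-c3cc(CC=C(C)C)c(OC(C)=O)c(OCOC)c3)c(OC(C)=O)c(=O)c12
F2 | step 8 | 3,7,4'-tri-O-acetyl-5,3'-di-O-MOM-8-(1,1-dimethylallyl)-5'-prenylquercetin | COCOc1cc(OC(C)=O)c(C(C)(C)C=C)c2oc(-c3cc(CC=C(C)C)c(OC(C)=O)c(OCOC)c3)c(OC(C)=O)c(=O)c12
F3 | step 7 | (±)-5-(methoxymethoxy)-2-[3-(methoxymethoxy)-4-(2-methylbut-3-en-2-yloxy)phenyl]-7-(3-methylbut-2-enyloxy)chroman-4-one (racemic, one enantiomer drawn) | O=C1C[C@H](c2ccc(OC(C)(C)C=C)c(OCOC)c2)Oc2cc(OCC=C(C)C)cc(OCOC)c12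
F4 | step 3 | 4-(benzyloxy)-3-hydroxybenzaldehyde | O=Cc1ccc(OCc2ccccc2)c(O)c1
F5 | step 3 | 4-(benzyloxy)-3-(methoxymethoxy)benzaldehyde | O=Cc1ccc(OCc2ccccc2)c(OCOC)c1
F6 | step 3 | 4-hydroxy-3-(methoxymethoxy)benzaldehyde | O=Cc1ccc(O)c(OCOC)c1
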